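## Retrosynthetic overview

1. The butenolide is attached last by Suzuki–Miyaura coupling (C12–C13) of an (E)-alkenylboronate that comes from the C11 aldehyde of the bicyclic core by Takai–Utimoto olefination (C11=C12).
2. The bicyclic core comes from a tricyclic lactone by excision of one temporary carbonyl carbon at C6. That tricycle is made in one radical bicyclization of a monocyclic precursor, forming C5–C10 (ring A) and then C6–C7 (ring B).
3. Enabling feature: O19 (on C4) and C6 both sit one atom from C5 and are cis on ring A. One carbonyl carbon can therefore bridge them as an unsaturated δ-lactone (ring C4–C19–O–C(=O)–C6=C5), which activates C5 as radical acceptor, fixes the C5 configuration and leaves an α-carbonyl radical at C6. The C8=C17 methylene next to C7 is written back to a 2-(sulfonylmethyl)allyl unit, and the quaternary C10 with its C20 methyl to a tertiary carbinol oxalate.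
4. The precursor comes from acrylation and ring-closing metathesis of the vinyl diol formed by iridium-catalysed tert-(hydroxy)prenylation (sets C3 and C4). The alcohol used there carries C9, set by Sharpless epoxidation and cuprate opening of an allylic alcohol made by alkyne carboalumination.
5. Ring order: temporary lactone, then ring A and ring B in the same step, then removal of the lactone carbon, then the butenolide.

Key step: step 12

Remarks:
- Locants C1–C20 in names and comments are the labdane locants of the target; C6′ is the temporary lactone carbonyl carbon.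
- Assumption: the (S)-Tol-BINAP iridium catalyst of step 6 is taken to give the (3R,4R) anti diol; if the sense of induction is the opposite, the (R)-ligand is used.
- The CIP descriptor at C9 changes from S to R on cyclization because ligand priorities change; there is no inversion.
- The four starting materials are taken to be commercially available.

## Route

Step 1
Reactants: 1 tert-butyldimethyl(pent-4-yn-1-yloxy)silane
Product: 3 (E)-7-[(tert-butyldimethylsilyl)oxy]-3-methylhept-2-en-1-ol, via alkenyldimethylalane 2 (not isolated)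
Conditions: AlMe3, Cp2ZrCl2 (25 mol %), CH2Cl2, 0 °C to rt; then n-BuLi, (CH2O)n, THF, −78 °C to rt
Reagents that add atoms: trimethylaluminium C[Al](C)C; formaldehyde (as paraformaldehyde) C=O
Why: Negishi zirconium-catalysed carboalumination adds methyl and aluminium syn across the terminal alkyne with the metal on the terminal carbon, and hydroxymethylation of the derived alanate with retention should give the (E)-allylic alcohol carrying the C20 methyl and the C11 carbinol.

Step 2
Reactants: 3 (E)-7-[(tert-butyldimethylsilyl)oxy]-3-methylhept-2-en-1-ol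
Product: 4 [(2R,3R)-3-{3-[(tert-butyldimethylsilyl)oxy]propyl}-3-methyloxiran-2-yl]methanol
Conditions: Ti(OiPr)4 (10 mol %), D-(−)-diethyl tartrate (12 mol %), t-BuOOH, 4 Å molecular sieves, CH2Cl2, −20 °C
Reagents that add atoms: tert-butyl hydroperoxide CC(C)(C)OO
Why: Sharpless asymmetric epoxidation, in which the tartrate selects the alkene face; D-(−)-tartrate should give the (2R,3R) epoxide and so fix the carbon that becomes C9.

Step 3
Reactants: 4 [(2R,3R)-3-{3-[(tert-butyldimethylsilyl)oxy]propyl}-3-methyloxiran-2-yl]methanol; 5 (2-bromoallyl)trimethylsilane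
Product: 6 (2S,3R)-6-[(tert-butyldimethylsilyl)oxy]-3-methyl-2-[3-(trimethylsilyl)prop-1-en-2-yl]hexane-1,3-diol
Conditions: CH2=C(CH2SiMe3)MgBr (from 5, Mg, THF), CuI (30 mol %), THF, −30 to 0 °C
Reagents that add atoms: none
Why: Copper-catalysed Grignard opening of a 2,3-epoxy alcohol; the fully substituted epoxide carbon (C10) cannot undergo SN2 attack, so the alkenyl group should enter at C9 with inversion and give the 1,3-diol with C9 set.

Step 4
Reactants: 6 (2S,3R)-6-[(tert-butyldimethylsilyl)oxy]-3-methyl-2-[3-(trimethylsilyl)prop-1-en-2-yl]hexane-1,3-diol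
Product: 7 (4R,5S)-4-{3-[(tert-butyldimethylsilyl)oxy]propyl}-2,2,4-trimethyl-5-[3-(trimethylsilyl)prop-1-en-2-yl]-1,3-dioxane
Conditions: Me2C(OMe)2, PPTS (cat.), CH2Cl2, rt
Reagents that add atoms: 2,2-dimethoxypropane COC(C)(C)OC
Why: Acid-catalysed transketalization ties the primary and tertiary hydroxyls into a 1,3-dioxane, masking the tertiary C10 hydroxyl, which would otherwise form a lactol with the C3 aldehyde generated in step 6.

Step 5
Reactants: 7 (4R,5S)-4-{3-[(tert-butyldimethylsilyl)oxy]propyl}-2,2,4-trimethyl-5-[3-(trimethylsilyl)prop-1-en-2-yl]-1,3-dioxane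
Product: 8 3-{(4R,5S)-2,2,4-trimethyl-5-[3-(trimethylsilyl)prop-1-en-2-yl]-1,3-dioxan-4-yl}propan-1-ol
Conditions: Bu4NF, AcOH, THF, rt
Reagents that add atoms: none
Why: Buffered fluoride cleavage of the primary silyl ether frees the C3 hydroxyl; the acetonide and the allylsilane should tolerate these conditions.

Step 6
Reactants: 8 3-{(4R,5S)-2,2,4-trimethyl-5-[3-(trimethylsilyl)prop-1-en-2-yl]-1,3-dioxan-4-yl}propan-1-ol; 9 2-methyl-2-vinyloxirane (isoprene monoxide)
Product: 10 (2R,3R)-2-ethenyl-2-methyl-5-{(4R,5S)-2,2,4-trimethyl-5-[3-(trimethylsilyl)prop-1-en-2-yl]-1,3-dioxan-4-yl}pentane-1,3-diol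
Conditions: [Ir(cod)Cl]2 (2.5 mol %), (S)-Tol-BINAP (5 mol %), 4-cyano-3-nitrobenzoic acid (10 mol %), K3PO4 (cat.), THF, 60 °C
Reagents that add atoms: none
Why: Iridium-catalysed tert-(hydroxy)prenylation by alcohol-to-allyl hydrogen transfer: the alcohol is dehydrogenated to the aldehyde and attacked by the σ-allyliridium from isoprene monoxide through a closed chair transition state, the bisphosphine setting C3 and the (E)-allyl geometry setting the anti relationship at the quaternary C4 (methyl, C19 hydroxymethyl, C5 vinyl).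

Step 7
Reactants: 10 (2R,3R)-2-ethenyl-2-methyl-5-{(4R,5S)-2,2,4-trimethyl-5-[3-(trimethylsilyl)prop-1-en-2-yl]-1,3-dioxan-4-yl}pentane-1,3-diol
Product: 12 (2R,3R)-2-ethenyl-2-methyl-3-[(triethylsilyl)oxy]-5-{(4R,5S)-2,2,4-trimethyl-5-[3-(trimethylsilyl)prop-1-en-2-yl]-1,3-dioxan-4-yl}pentyl prop-2-enoate, via hydroxy acrylate 11 (not isolated)
Conditions: CH2=CHCOCl, Et3N, CH2Cl2, −78 °C; then Et3SiCl, imidazole, DMAP (cat.), rt
Reagents that add atoms: acryloyl chloride C=CC(Cl)=O; chlorotriethylsilane CC[Si](Cl)(CC)CC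
Why: Kinetic acylation should select the primary C19 hydroxyl over the hindered secondary C3 hydroxyl, and silylating C3 in the same flask blocks migration of the acyl group to O3.

Step 8
Reactants: 12 (2R,3R)-2-ethenyl-2-methyl-3-[(triethylsilyl)oxy]-5-{(4R,5S)-2,2,4-trimethyl-5-[3-(trimethylsilyl)prop-1-en-2-yl]-1,3-dioxan-4-yl}pentyl prop-2-enoate
Product: 13 (5R)-5-methyl-5-[(1R)-1-[(triethylsilyl)oxy]-3-{(4R,5S)-2,2,4-trimethyl-5-[3-(trimethylsilyl)prop-1-en-2-yl]-1,3-dioxan-4-yl}propyl]-5,6-dihydro-2H-pyran-2-one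
Conditions: second-generation Grubbs catalyst (5 mol %), CH2Cl2 (5 mM), 40 °C
Reagents that add atoms: none
Why: Ring-closing metathesis of the acrylate with the vinyl group gives the six-membered unsaturated lactone with loss of ethene; the 1,1-disubstituted allylsilane alkene is too hindered to compete.

Step 9
Reactants: 13 (5R)-5-methyl-5-[(1R)-1-[(triethylsilyl)oxy]-3-{(4R,5S)-2,2,4-trimethyl-5-[3-(trimethylsilyl)prop-1-en-2-yl]-1,3-dioxan-4-yl}propyl]-5,6-dihydro-2H-pyran-2-one
Product: 15 (5R)-5-{(1R,4R,5S)-4-hydroxy-5-(hydroxymethyl)-4-methyl-6-[(phenylsulfonyl)methyl]-1-[(triethylsilyl)oxy]hept-6-en-1-yl}-5-methyl-5,6-dihydro-2H-pyran-2-one, via allyl sulfone acetonide 14 (not isolated)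
Conditions: PhSO2Cl, [Cu(dap)2]Cl (1 mol %; dap = 2,9-bis(4-methoxyphenyl)-1,10-phenanthroline), MeCN, green LEDs, rt; then MeOH, PPTS (cat.), 0 °C
Reagents that add atoms: benzenesulfonyl chloride O=S(=O)(Cl)c1ccccc1
Why: Photocatalytic atom-transfer sulfonylation with the monovalent copper complex adds the sulfonyl radical to the allylsilane terminus and loss of Me3SiCl gives the transposed allyl sulfone (the electron-poor lactone alkene is inert to the electrophilic sulfonyl radical); PPTS in MeOH then cleaves the strained acetonide.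

Step 10
Reactants: 15 (5R)-5-{(1R,4R,5S)-4-hydroxy-5-(hydroxymethyl)-4-methyl-6-[(phenylsulfonyl)methyl]-1-[(triethylsilyl)oxy]hept-6-en-1-yl}-5-methyl-5,6-dihydro-2H-pyran-2-one
Product: 16 (5R)-5-{(1R,4R,5S)-5-{[(tert-butyldimethylsilyl)oxy]methyl}-4-hydroxy-4-methyl-6-[(phenylsulfonyl)methyl]-1-[(triethylsilyl)oxy]hept-6-en-1-yl}-5-methyl-5,6-dihydro-2H-pyran-2-one
Conditions: t-BuMe2SiCl, imidazole, CH2Cl2, 0 °C to rt
Reagents that add atoms: tert-butylchlorodimethylsilane CC(C)(C)[Si](C)(C)Cl
Why: Silyl chloride with imidazole should protect the primary C11 hydroxyl and leave the hindered tertiary C10 hydroxyl free for step 11.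

Step 11
Reactants: 16 (5R)-5-{(1R,4R,5S)-5-{[(tert-butyldimethylsilyl)oxy]methyl}-4-hydroxy-4-methyl-6-[(phenylsulfonyl)methyl]-1-[(triethylsilyl)oxy]hept-6-en-1-yl}-5-methyl-5,6-dihydro-2H-pyran-2-one
Product: 17 methyl oxalate of the tertiary C10 hydroxyl of 16
Conditions: MeO2CCOCl, Et3N, DMAP (cat.), CH2Cl2, 0 °C to rt
Reagents that add atoms: methyl chlorooxoacetate COC(=O)C(Cl)=O
Why: DMAP-catalysed acylation of the tertiary alcohol gives the mixed oxalate, the established precursor of tertiary alkyl radicals.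

Step 12
Reactants: 17 methyl oxalate of the tertiary C10 hydroxyl of 16
Product: 19 (3R,4R,5S,6S,9R,10R)-11-[(tert-butyldimethylsilyl)oxy]-3-[(triethylsilyl)oxy]-12,13,14,15,16-pentanorlabd-8(17)-ene-6-carboxylic acid 19-lactone, via cesium oxalate 18 (not isolated)
Conditions: CsOH (1.0 equiv), THF/H2O, 0 °C, then evaporation; Ir[dF(CF3)ppy]2(dtbbpy)PF6 (1 mol %), DME/DMF (3:1, 5 mM), blue LEDs, 60 °C
Reagents that add atoms: none
Why: Proposed new method: oxidation of the oxalate by the photoexcited iridium complex releases two CO2 and the tertiary C10 radical, which adds 6-exo-trig to C5, the β-carbon of the unsaturated δ-lactone (ring A); the electrophilic lactone α-radical at C6 then adds 6-endo-trig to the CH2 terminus (C7) of the 2-substituted allyl sulfone (ring B), and β-scission of PhSO2• creates the C8=C17 methylene, the sulfonyl radical being reduced to sulfinate by the reduced photocatalyst so that the cycle is redox-neutral. The closest known reaction types are the photoredox Giese addition of tertiary radicals from alkyl oxalates to butenolides and unsaturated lactones and the radical allylation of carbon radicals with allyl sulfones; only their union in one intramolecular bicyclization is untested. C5 is controlled by the tether: the C3–C2–C1 chain hangs from C4 of the lactone ring, so C10 can reach C5 only on the face cis to that chain, and with the 4R centre this is the required 5S configuration. C10 is controlled by a chair transition state for ring A in which the C20 methyl is axial (syn to the C19 methylene of the lactone) and the branched C9 substituent equatorial; C6 and C9 are then trans-diequatorial on ring A, so ring B closes trans-fused with C11 equatorial on the preset C9 centre, and the temporary C6 centre follows from cis-annulation onto the lactone. The step needs 6-endo rather than 5-exo attack of the C6 radical and ring closure faster than its reduction, which the 1,1-disubstituted alkene carbon C8 with its fragmenting β-sulfonyl group, the rigid cis-bicycle holding C6 next to C7, high dilution and a low photocatalyst loading should secure.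

Step 13
Reactants: 19 (3R,4R,5S,6S,9R,10R)-11-[(tert-butyldimethylsilyl)oxy]-3-[(triethylsilyl)oxy]-12,13,14,15,16-pentanorlabd-8(17)-ene-6-carboxylic acid 19-lactone
Product: 21 (3R,4R,5S,9R,10R)-11-[(tert-butyldimethylsilyl)oxy]-3-[(triethylsilyl)oxy]-12,13,14,15,16-pentanorlabd-8(17)-en-19-ol, via lithium carboxylate 20 (not isolated)
Conditions: LiOH (1.1 equiv), THF/H2O, rt, then evaporation; Ir[dF(CF3)ppy]2(dtbbpy)PF6 (2 mol %), 2,4,6-triisopropylbenzenethiol (20 mol %), DMSO/H2O, blue LEDs, rt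
Reagents that add atoms: none
Why: Saponification opens the δ-lactone and photoredox hydrodecarboxylation (carboxylate oxidation, loss of CO2, hydrogen-atom transfer from the thiol cocatalyst) replaces the temporary carboxyl by hydrogen, so C6 becomes CH2 and O19 is the only free hydroxyl.

Step 14
Reactants: 21 (3R,4R,5S,9R,10R)-11-[(tert-butyldimethylsilyl)oxy]-3-[(triethylsilyl)oxy]-12,13,14,15,16-pentanorlabd-8(17)-en-19-ol
Product: 22 (3R,4R,5S,9R,10R)-11-[(tert-butyldimethylsilyl)oxy]-3-[(triethylsilyl)oxy]-12,13,14,15,16-pentanorlabd-8(17)-en-19-yl acetate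
Conditions: Ac2O, pyridine, DMAP (cat.), CH2Cl2, rt
Reagents that add atoms: acetic anhydride CC(=O)OC(C)=O
Why: DMAP-catalysed esterification of the single free (primary, C19) hydroxyl, so no site selectivity is required.

Step 15
Reactants: 22 (3R,4R,5S,9R,10R)-11-[(tert-butyldimethylsilyl)oxy]-3-[(triethylsilyl)oxy]-12,13,14,15,16-pentanorlabd-8(17)-en-19-yl acetate
Product: 23 (3R,4R,5S,9R,10R)-3,11-dihydroxy-12,13,14,15,16-pentanorlabd-8(17)-en-19-yl acetate
Conditions: HF·pyridine, pyridine, THF, 0 °C to rt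
Reagents that add atoms: none
Why: Fluoride cleavage of both silyl ethers under mildly acidic, buffered conditions that should not promote acetyl migration from O19 to O3.

Step 16
Reactants: 23 (3R,4R,5S,9R,10R)-3,11-dihydroxy-12,13,14,15,16-pentanorlabd-8(17)-en-19-yl acetate
Product: 24 (3R,4R,5S,9R,10R)-3-hydroxy-11-oxo-12,13,14,15,16-pentanorlabd-8(17)-en-19-yl acetate
Conditions: TEMPO (10 mol %), PhI(OAc)2, CH2Cl2, rt
Reagents that add atoms: none
Why: Oxoammonium (TEMPO) oxidation is selective for the primary C11 alcohol over the hindered secondary C3 alcohol and is non-basic, so the epimerizable β,γ-unsaturated aldehyde should not isomerize.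

Step 17
Reactants: 24 (3R,4R,5S,9R,10R)-3-hydroxy-11-oxo-12,13,14,15,16-pentanorlabd-8(17)-en-19-yl acetate
Product: 25 (3R,4R,5S,9R,10R,11E)-3-hydroxy-12-(4,4,5,5-tetramethyl-1,3,2-dioxaborolan-2-yl)-13,14,15,16-tetranorlabda-8(17),11-dien-19-yl acetate
Conditions: CrCl2 (8 equiv), Cl2CHBpin, LiI, THF, rt
Reagents that add atoms: 2-(dichloromethyl)-4,4,5,5-tetramethyl-1,3,2-dioxaborolane ClC(Cl)B1OC(C)(C)C(C)(C)O1
Why: Takai–Utimoto olefination with the geminal dichromium reagent formed by divalent chromium should give the (E)-alkenylboronate under non-basic conditions that tolerate the free hydroxyl and the acetate.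

Step 18
Reactants: 25 (3R,4R,5S,9R,10R,11E)-3-hydroxy-12-(4,4,5,5-tetramethyl-1,3,2-dioxaborolan-2-yl)-13,14,15,16-tetranorlabda-8(17),11-dien-19-yl acetate; 26 3-bromofuran-2(5H)-one
Product: 27 (3R,4R,5S,9R,10R,11E)-19-acetoxy-3-hydroxylabda-8(17),11,13-trien-16,15-olide (19-O-acetyl-14-deoxy-11,12-didehydroandrographolide)
Conditions: PdCl2(dppf) (5 mol %), K3PO4, THF/H2O, rt
Reagents that add atoms: none
Why: Suzuki–Miyaura coupling with retention of the (E)-alkene geometry joins C12 to C13 of the butenolide; phosphate base at room temperature should spare the acetate and the base-sensitive butenolide.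

## Compound list

1 | tert-butyldimethyl(pent-4-yn-1-yloxy)silane | C#CCCCO[Si](C)(C)C(C)(C)C | starting material
2 | (E)-{5-[(tert-butyldimethylsilyl)oxy]-2-methylpent-1-en-1-yl}dimethylalane (not isolated) | C[Al](C)/C=C(\C)CCCO[Si](C)(C)C(C)(C)C | intermediate
3 | (E)-7-[(tert-butyldimethylsilyl)oxy]-3-methylhept-2-en-1-ol | OC/C=C(\C)CCCO[Si](C)(C)C(C)(C)C | intermediate
4 | [(2R,3R)-3-{3-[(tert-butyldimethylsilyl)oxy]propyl}-3-methyloxiran-2-yl]methanol | CC(C)(C)[Si](C)(C)OCCC[C@@]1(C)O[C@@H]1CO | intermediate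
5 | (2-bromoallyl)trimethylsilane | C=C(Br)C[Si](C)(C)C | starting material
6 | (2S,3R)-6-[(tert-butyldimethylsilyl)oxy]-3-methyl-2-[3-(trimethylsilyl)prop-1-en-2-yl]hexane-1,3-diol | CC(C)(C)[Si](C)(C)OCCC[C@@](C)(O)[C@@H](C(=C)C[Si](C)(C)C)CO | intermediate
7 | (4R,5S)-4-{3-[(tert-butyldimethylsilyl)oxy]propyl}-2,2,4-trimethyl-5-[3-(trimethylsilyl)prop-1-en-2-yl]-1,3-dioxane | CC(C)(C)[Si](C)(C)OCCC[C@@]1(C)OC(C)(C)OC[C@@H]1C(=C)C[Si](C)(C)C | intermediate
8 | 3-{(4R,5S)-2,2,4-trimethyl-5-[3-(trimethylsilyl)prop-1-en-2-yl]-1,3-dioxan-4-yl}propan-1-ol | OCCC[C@@]1(C)OC(C)(C)OC[C@@H]1C(=C)C[Si](C)(C)C | intermediate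
9 | 2-methyl-2-vinyloxirane (isoprene monoxide, racemic) | CC1(C=C)CO1 | starting material
10 | (2R,3R)-2-ethenyl-2-methyl-5-{(4R,5S)-2,2,4-trimethyl-5-[3-(trimethylsilyl)prop-1-en-2-yl]-1,3-dioxan-4-yl}pentane-1,3-diol | C=C[C@](C)(CO)[C@H](O)CC[C@@]1(C)OC(C)(C)OC[C@@H]1C(=C)C[Si](C)(C)C | intermediate
11 | (2R,3R)-2-ethenyl-3-hydroxy-2-methyl-5-{(4R,5S)-2,2,4-trimethyl-5-[3-(trimethylsilyl)prop-1-en-2-yl]-1,3-dioxan-4-yl}pentyl prop-2-enoate (not isolated) | C=CC(=O)OC[C@@](C)(C=C)[C@H](O)CC[C@@]1(C)OC(C)(C)OC[C@@H]1C(=C)C[Si](C)(C)C | intermediate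
12 | (2R,3R)-2-ethenyl-2-methyl-3-[(triethylsilyl)oxy]-5-{(4R,5S)-2,2,4-trimethyl-5-[3-(trimethylsilyl)prop-1-en-2-yl]-1,3-dioxan-4-yl}pentyl prop-2-enoate | C=CC(=O)OC[C@@](C)(C=C)[C@H](O[Si](CC)(CC)CC)CC[C@@]1(C)OC(C)(C)OC[C@@H]1C(=C)C[Si](C)(C)C | intermediate
13 | (5R)-5-methyl-5-[(1R)-1-[(triethylsilyl)oxy]-3-{(4R,5S)-2,2,4-trimethyl-5-[3-(trimethylsilyl)prop-1-en-2-yl]-1,3-dioxan-4-yl}propyl]-5,6-dihydro-2H-pyran-2-one | O=C1OC[C@@](C)(C=C1)[C@H](O[Si](CC)(CC)CC)CC[C@@]2(C)OC(C)(C)OC[C@@H]2C(=C)C[Si](C)(C)C | intermediate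
14 | (5R)-5-methyl-5-[(1R)-3-{(4R,5S)-2,2,4-trimethyl-5-[3-(phenylsulfonyl)prop-1-en-2-yl]-1,3-dioxan-4-yl}-1-[(triethylsilyl)oxy]propyl]-5,6-dihydro-2H-pyran-2-one (not isolated) | O=C1OC[C@@](C)(C=C1)[C@H](O[Si](CC)(CC)CC)CC[C@@]2(C)OC(C)(C)OC[C@@H]2C(=C)CS(=O)(=O)c1ccccc1 | intermediate
15 | (5R)-5-{(1R,4R,5S)-4-hydroxy-5-(hydroxymethyl)-4-methyl-6-[(phenylsulfonyl)methyl]-1-[(triethylsilyl)oxy]hept-6-en-1-yl}-5-methyl-5,6-dihydro-2H-pyran-2-one | O=C1OC[C@@](C)(C=C1)[C@H](O[Si](CC)(CC)CC)CC[C@@](C)(O)[C@@H](C(=C)CS(=O)(=O)c1ccccc1)CO | intermediate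
16 | (5R)-5-{(1R,4R,5S)-5-{[(tert-butyldimethylsilyl)oxy]methyl}-4-hydroxy-4-methyl-6-[(phenylsulfonyl)methyl]-1-[(triethylsilyl)oxy]hept-6-en-1-yl}-5-methyl-5,6-dihydro-2H-pyran-2-one | O=C1OC[C@@](C)(C=C1)[C@H](O[Si](CC)(CC)CC)CC[C@@](C)(O)[C@@H](C(=C)CS(=O)(=O)c1ccccc1)CO[Si](C)(C)C(C)(C)C | intermediate
17 | methyl oxalate of the tertiary C10 hydroxyl of 16 | O=C1OC[C@@](C)(C=C1)[C@H](O[Si](CC)(CC)CC)CC[C@@](C)(OC(=O)C(=O)OC)[C@@H](C(=C)CS(=O)(=O)c1ccccc1)CO[Si](C)(C)C(C)(C)C | intermediate
18 | cesium salt of the hydrogen oxalate of the tertiary C10 hydroxyl of 16 (not isolated) | O=C1OC[C@@](C)(C=C1)[C@H](O[Si](CC)(CC)CC)CC[C@@](C)(OC(=O)C(=O)[O-])[C@@H](C(=C)CS(=O)(=O)c1ccccc1)CO[Si](C)(C)C(C)(C)C.[Cs+] | intermediate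
19 | (3R,4R,5S,6S,9R,10R)-11-[(tert-butyldimethylsilyl)oxy]-3-[(triethylsilyl)oxy]-12,13,14,15,16-pentanorlabd-8(17)-ene-6-carboxylic acid 19-lactone | C=C1C[C@H]3[C@@H]2[C@](C)(COC3=O)[C@H](O[Si](CC)(CC)CC)CC[C@@]2(C)[C@@H]1CO[Si](C)(C)C(C)(C)C | intermediate
20 | lithium (3R,4R,5S,6S,9R,10R)-11-[(tert-butyldimethylsilyl)oxy]-19-hydroxy-3-[(triethylsilyl)oxy]-12,13,14,15,16-pentanorlabd-8(17)-ene-6-carboxylate (not isolated) | C=C1C[C@H](C(=O)[O-])[C@@H]2[C@](C)(CO)[C@H](O[Si](CC)(CC)CC)CC[C@@]2(C)[C@@H]1CO[Si](C)(C)C(C)(C)C.[Li+] | intermediate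
21 | (3R,4R,5S,9R,10R)-11-[(tert-butyldimethylsilyl)oxy]-3-[(triethylsilyl)oxy]-12,13,14,15,16-pentanorlabd-8(17)-en-19-ol | C=C1CC[C@@H]2[C@](C)(CO)[C@H](O[Si](CC)(CC)CC)CC[C@@]2(C)[C@@H]1CO[Si](C)(C)C(C)(C)C | intermediate
22 | (3R,4R,5S,9R,10R)-11-[(tert-butyldimethylsilyl)oxy]-3-[(triethylsilyl)oxy]-12,13,14,15,16-pentanorlabd-8(17)-en-19-yl acetate | C=C1CC[C@@H]2[C@](C)(COC(C)=O)[C@H](O[Si](CC)(CC)CC)CC[C@@]2(C)[C@@H]1CO[Si](C)(C)C(C)(C)C | intermediate
23 | (3R,4R,5S,9R,10R)-3,11-dihydroxy-12,13,14,15,16-pentanorlabd-8(17)-en-19-yl acetate | C=C1CC[C@@H]2[C@](C)(COC(C)=O)[C@H](O)CC[C@@]2(C)[C@@H]1CO | intermediate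
24 | (3R,4R,5S,9R,10R)-3-hydroxy-11-oxo-12,13,14,15,16-pentanorlabd-8(17)-en-19-yl acetate | C=C1CC[C@@H]2[C@](C)(COC(C)=O)[C@H](O)CC[C@@]2(C)[C@@H]1C=O | intermediate
25 | (3R,4R,5S,9R,10R,11E)-3-hydroxy-12-(4,4,5,5-tetramethyl-1,3,2-dioxaborolan-2-yl)-13,14,15,16-tetranorlabda-8(17),11-dien-19-yl acetate | C=C1CC[C@@H]2[C@](C)(COC(C)=O)[C@H](O)CC[C@@]2(C)[C@@H]1/C=C/B1OC(C)(C)C(C)(C)O1 | intermediate
26 | 3-bromofuran-2(5H)-one | O=C1OCC=C1Br | starting material
27 | (3R,4R,5S,9R,10R,11E)-19-acetoxy-3-hydroxylabda-8(17),11,13-trien-16,15-olide | C=C1CC[C@@H]2[C@](C)(COC(C)=O)[C@H](O)CC[C@@]2(C)[C@@H]1/C=C/C1=CCOC1=O | target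

## Step count and risks

Total step count: 18. Longest linear sequence: 18 steps (from 1 to 27).

Steps most likely to fail:

1. Step 12 (Proposed new method). The C6 radical may be reduced by the reduced photocatalyst before ring B closes. The alkoxycarbonyl radical may also be trapped by the nearby allyl sulfone alkene before the second CO2 is lost, or the hindered 6-exo addition may be outrun by hydrogen abstraction. Fallback with known chemistry, run stepwise: starting from 18, the oxalate Giese addition is carried out under the same photocatalyst with 2,4,6-triisopropylbenzenethiol and water as hydrogen source, so that the sequence stops after ring A at the cis-fused bicyclic lactone with C6 as CH2 and the allyl sulfone intact, F1. Ring B is then closed by intramolecular Tsuji–Trost allylation: the lithium enolate of the lactone (LiN(SiMe3)2, THF, −78 °C) attacks the π-allyl complex formed from the allyl sulfone and Pd(PPh3)4 (zerovalent palladium), which returns to the route at 19.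

2. Step 13. The hindered lactone may open slowly, the hydroxy acid may relactonize before the carboxylate is oxidized, and thiyl radicals may add to the exocyclic methylene. Fallback: starting from 19, reduction with i-Bu2AlH (CH2Cl2, −78 °C) gives the C6′ lactol F2. Tsuji–Wilkinson decarbonylation of its open hydroxy-aldehyde form with RhCl(PPh3)3 (stoichiometric, toluene, 110 °C) then removes the carbon as CO and returns to the route at 21.

3. Step 3. SN2 attack of the bulky 2-substituted alkenyl copper reagent at the hindered C9 may be slow, allowing Payne rearrangement and opening at C11 or loss of the allylsilane. Fallback: starting from 4, the smaller isopropenylmagnesium bromide with CuI opens the epoxide to the isopropenyl diol F3. Alkoxide-directed allylic lithiation of the isopropenyl methyl group (n-BuLi, TMEDA, Et2O) and quenching with Me3SiCl gives the C,O,O-tris(trimethylsilyl) compound F4. Citric acid in MeOH removes the two O-silyl groups and returns to the route at 6.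

## Further compounds

F1 | step 12 | (3R,4R,5S,9S,10R) cis-fused bicyclic δ-lactone with ring A closed (C5–C10), C6 as CH2 and the 2-[(phenylsulfonyl)methyl]allyl group still on C9 | O=C1C[C@@H]2[C@](C)(CO1)[C@H](O[Si](CC)(CC)CC)CC[C@@]2(C)[C@@H](C(=C)CS(=O)(=O)c1ccccc1)CO[Si](C)(C)C(C)(C)C
F2 | step 13 | C6′ lactol (hemiacetal) of 19 | C=C1C[C@H]3[C@@H]2[C@](C)(COC3O)[C@H](O[Si](CC)(CC)CC)CC[C@@]2(C)[C@@H]1CO[Si](C)(C)C(C)(C)C
F3 | step 3 | (2S,3R)-6-[(tert-butyldimethylsilyl)oxy]-3-methyl-2-(prop-1-en-2-yl)hexane-1,3-diol | CC(C)(C)[Si](C)(C)OCCC[C@@](C)(O)[C@@H](C(C)=C)CO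
F4 | step 3 | 1,3-bis-O-trimethylsilyl ether of 6 | CC(C)(C)[Si](C)(C)OCCC[C@@](C)(O[Si](C)(C)C)[C@@H](C(=C)C[Si](C)(C)C)CO[Si](C)(C)C
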